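## Retrosynthetic overview

1. The target comes from an epoxy alcohol by C1 acetylation and C3 senecioylation; the C1 carbinol comes from chelation-controlled reduction of a cis-α,β-epoxy ketone in the ten-membered ring.
2. The ten-membered ring with its (E)-C5=C6 olefin comes from a ring-expanding Grob (Wharton) fragmentation of a cis-fused bicyclo[5.3.0]decane 1,3-diol monomesylate (the C1–C5 ring-fusion bond is cleaved).
3. In the bicycle, the epoxide (C9, C10) is set by hydroxyl-directed epoxidation, the seven-membered ring by intramolecular alkenyllithium addition to the C1 ketone, and the C5–C6 bond by a reductive aldol between a cyclopentenone and a (Z)-iodo enal.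
4. The cyclopentenone carrying C2 and C3 comes from an enantioselective oxa-Piancatelli rearrangement of a furyl carbinol (3-methylfurfural + i-PrMgCl); the iodo enal comes from carbocupration of propyne.
5. Ring order: cyclopentenone (five), fused cycloheptene (seven), oxirane (three), then the ten-membered ring by expansion.

## Labels and assumptions

- Labels: C1–C10 are the ring carbons of the target and are used for every intermediate. C1 bears OAc, C2 isopropyl, C3 the senecioate, C4 is CH2, C5(CH3)=C6, C7 and C8 are CH2, and C9(CH3)–O–C10 is the epoxide.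
- Bicyclic names use bicyclo[5.3.0]decane locants 1, 2, 3, 6, 7, 9, 10 for route atoms C1, C10, C9, C6, C5, C3, C2.
- Assumption: 3-methylfuran-2-carbaldehyde, i-PrMgCl solution, 2-(2-bromoethyl)-1,3-dioxolane and propyne are bought.
- Assumption: the enantiomer of the acid in step 2 that gives (4S,5R)-4 can be assigned by a test reaction.
- Assumption (fallback to step 2): the lipase acetylates the (4R,5S) antipode, the branched flank acting as the large group.

## Route

Step 1
Reactants: 1 3-methylfuran-2-carbaldehyde; 2 isopropylmagnesium chloride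
Product: 3 2-methyl-1-(3-methylfuran-2-yl)propan-1-ol (racemic)
Conditions: i-PrMgCl (1.2 equiv), THF, 0 °C; then H2O
Reagents that add atoms: none
Why: Grignard 1,2-addition to the aldehyde; the carbinol centre is left racemic because it becomes sp2 in step 2.

Step 2
Reactants: 3 2-methyl-1-(3-methylfuran-2-yl)propan-1-ol
Product: 4 (4S,5R)-4-hydroxy-2-methyl-5-(propan-2-yl)cyclopent-2-en-1-one
Conditions: 3,3'-bis(2,4,6-triisopropylphenyl)-1,1'-binaphthyl-2,2'-diyl N-triflylphosphoramide (5 mol %, the enantiomer that furnishes (4S,5R)-4), H2O (5 equiv), CHCl3, 40 °C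
Reagents that add atoms: water, O
Why: Proposed new method: an enantioselective oxa-Piancatelli rearrangement in which the chiral acid ionises the furyl carbinol, water adds at the free furan α-position, ring opening gives a hydroxypentadienyl cation that stays ion-paired with the chiral phosphoramidate, and the anion fixes the sense of the conrotatory 4π ring closure (trans C2/C3 by mechanism, absolute configuration by catalyst); the closest known reactions are the chiral-acid-catalysed aza-Piancatelli rearrangement with anilines and the racemic aqueous Piancatelli rearrangement.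

Step 3
Reactants: 4 (4S,5R)-4-hydroxy-2-methyl-5-(propan-2-yl)cyclopent-2-en-1-one
Product: 5 (4S,5R)-4-[(tert-butyldimethylsilyl)oxy]-2-methyl-5-(propan-2-yl)cyclopent-2-en-1-one
Conditions: TBSCl, imidazole, DMF, rt
Reagents that add atoms: tert-butyldimethylsilyl chloride, CC(C)(C)[Si](C)(C)Cl
Why: Silyl ether protection of the C3 hydroxyl so that it survives hydride, organolithium, oxidant and alkoxide; no stereocentre is touched.

Step 4
Reactants: 6 2-(2-bromoethyl)-1,3-dioxolane; 7 propyne
Product: 11 2-[(3Z)-4-iodo-3-methylbut-3-en-1-yl]-1,3-dioxolane, via Grignard reagent 8 (not isolated), via alkylcopper 9 (not isolated), via alkenylcopper 10 (not isolated)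
Conditions: Mg, THF, 25 °C; CuBr·SMe2, Et2O–Me2S, −45 °C; propyne, −25 °C; I2, −78 → 0 °C
Reagents that add atoms: iodine, II
Why: Normant carbocupration: syn addition of the alkylcopper across propyne places chain and copper cis, and iodinolysis with retention gives the (Z)-iodide that fixes the later cis C9–C10 geometry.

Step 5
Reactants: 11 2-[(3Z)-4-iodo-3-methylbut-3-en-1-yl]-1,3-dioxolane
Product: 12 (4Z)-5-iodo-4-methylpent-4-enal
Conditions: 1 M HCl, THF, rt
Reagents that add atoms: water, O
Why: Acid-catalysed acetal hydrolysis; the alkenyl iodide is inert to dilute acid.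

Step 6
Reactants: 5 (4S,5R)-4-[(tert-butyldimethylsilyl)oxy]-2-methyl-5-(propan-2-yl)cyclopent-2-en-1-one; 12 (4Z)-5-iodo-4-methylpent-4-enal
Product: 14 (2S,4S,5R)-4-[(tert-butyldimethylsilyl)oxy]-2-[(4Z)-1-hydroxy-5-iodo-4-methylpent-4-en-1-yl]-2-methyl-5-(propan-2-yl)cyclopentan-1-one (both epimers at the carbinol carbon), via lithium enolate 13 (not isolated)
Conditions: LiBH(s-Bu)3 (1.05 equiv), THF, −78 °C; then 12, −78 °C; pH 7 buffer
Reagents that add atoms: none
Why: Reductive aldol: conjugate hydride addition gives the tetrasubstituted C1=C5 enolate regiospecifically, and the aldehyde is expected to add anti to the neighbouring C2 isopropyl group to set the C5 quaternary centre; the C6 carbinol forms as a mixture and is corrected in steps 8 and 10.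

Step 7
Reactants: 14 the aldol adduct
Product: 15 (1R,7S,9S,10R)-9-[(tert-butyldimethylsilyl)oxy]-3,7-dimethyl-10-(propan-2-yl)bicyclo[5.3.0]dec-2-ene-1,6-diol (cis-fused; both epimers at the secondary carbinol)
Conditions: t-BuLi (3.3 equiv), THF, −78 °C; then H2O
Reagents that add atoms: none
Why: Iodine–lithium exchange and intramolecular 1,2-addition of the (Z)-alkenyllithium to the C1 ketone (anionic cyclisation) close the seven-membered ring; the tether forces cis fusion, so the new C1 hydroxyl is cis to the C5 methyl and to the C2 isopropyl group.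

Step 8
Reactants: 15 the bicyclic diol
Product: 16 (1R,7R,9S,10R)-9-[(tert-butyldimethylsilyl)oxy]-1-hydroxy-3,7-dimethyl-10-(propan-2-yl)bicyclo[5.3.0]dec-2-en-6-one
Conditions: Dess–Martin periodinane, pyridine, CH2Cl2, 0 °C → rt
Reagents that add atoms: none
Why: Dess–Martin oxidation of the secondary C6 alcohol merges both carbinol epimers into one ketone; the tertiary allylic C1 alcohol cannot be oxidised.

Step 9
Reactants: 16 the bicyclic hydroxy ketone
Product: 17 (1R,2R,3S,7R,9S,10R)-9-[(tert-butyldimethylsilyl)oxy]-2,3-epoxy-1-hydroxy-3,7-dimethyl-10-(propan-2-yl)bicyclo[5.3.0]decan-6-one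
Conditions: VO(acac)2 (5 mol %), t-BuOOH (1.5 equiv), CH2Cl2, 0 °C → rt
Reagents that add atoms: tert-butyl hydroperoxide, CC(C)(C)OO
Why: Hydroxyl-directed epoxidation: the vanadium alkoxide of the tertiary allylic C1–OH delivers oxygen to the cycloheptene on its own face, which sets C9 and C10 (cis-epoxide) relative to C1 and through the ring fusion relative to C2.

Step 10
Reactants: 17 the epoxy hydroxy ketone
Product: 19 (1R,2R,3S,6R,7S,9S,10R)-9-[(tert-butyldimethylsilyl)oxy]-2,3-epoxy-3,7-dimethyl-10-(propan-2-yl)bicyclo[5.3.0]decane-1,6-diol, via diethylboron chelate 18 (not isolated)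
Conditions: Et2BOMe (1.2 equiv), THF–MeOH 4:1, −78 °C; NaBH4; MeOH co-evaporation
Reagents that add atoms: none
Why: Narasaka–Prasad syn-1,3-reduction: external hydride attacks the boron chelate from the face away from the chelating bridge, placing the C6 hydroxyl cis to C1–OH and so cis to the C5 methyl, the arrangement that leads to an (E)-olefin in step 11.

Step 11
Reactants: 19 the epoxy diol
Product: 21 (1S,3R,4S,6E,10S)-4-[(tert-butyldimethylsilyl)oxy]-6,10-dimethyl-3-(propan-2-yl)-11-oxabicyclo[8.1.0]undec-6-en-2-one, via mesylate 20 (not isolated)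
Conditions: MsCl (1.2 equiv), Et3N (1.5 equiv), THF, 0 °C; then t-BuOK (2.5 equiv), 0 °C → rt
Reagents that add atoms: none
Why: Ring-expanding Grob (Wharton) fragmentation: the secondary C6 hydroxyl is mesylated selectively, the C1 potassium alkoxide then pushes out the C1–C5 bond antiperiplanar to the equatorial mesylate, and the C1 ketone and the (E)-C5=C6 olefin form stereospecifically (C4 anti to C7 in the reacting conformer), while the cis relation of alkoxide to mesylate and to epoxide rules out oxetane formation and Payne rearrangement.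

Step 12
Reactants: 21 the ten-membered epoxy ketone
Product: 22 (1R,2R,3S,4S,6E,10S)-4-[(tert-butyldimethylsilyl)oxy]-6,10-dimethyl-3-(propan-2-yl)-11-oxabicyclo[8.1.0]undec-6-en-2-ol
Conditions: Zn(BH4)2, Et2O, −20 °C; then H2O
Reagents that add atoms: none
Why: Chelation-controlled reduction of an α,β-epoxy ketone: zinc bridges the carbonyl and epoxide oxygens and hydride enters anti to C9, giving the erythro (ring-cis) epoxy alcohol, which is (R) at C1.

Step 13
Reactants: 22 the epoxy alcohol
Product: 23 (1R,2R,3S,4S,6E,10S)-4-[(tert-butyldimethylsilyl)oxy]-6,10-dimethyl-3-(propan-2-yl)-11-oxabicyclo[8.1.0]undec-6-en-2-yl acetate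
Conditions: Ac2O, pyridine, DMAP (cat.), CH2Cl2, rt
Reagents that add atoms: acetic anhydride, CC(=O)OC(C)=O
Why: DMAP-catalysed acylation of the only free hydroxyl, with retention at C1.

Step 14
Reactants: 23 the silyl-protected acetate
Product: 24 (1R,2R,3R,4S,6E,10S)-4-hydroxy-6,10-dimethyl-3-(propan-2-yl)-11-oxabicyclo[8.1.0]undec-6-en-2-yl acetate
Conditions: TBAF, AcOH (1:1), THF, rt
Reagents that add atoms: none
Why: Fluoride desilylation buffered with acetic acid, so that the epoxide stays closed and the C1 acetate does not migrate to O3.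

Step 15
Reactants: 24 the hydroxy acetate
Product: 25 (1R,2R,3R,4S,6E,10S)-2-(acetyloxy)-6,10-dimethyl-3-(propan-2-yl)-11-oxabicyclo[8.1.0]undec-6-en-4-yl 3-methylbut-2-enoate (target)
Conditions: 3-methylbut-2-enoyl chloride, pyridine, DMAP (cat.), CH2Cl2, 0 °C → rt
Reagents that add atoms: 3-methylbut-2-enoyl chloride, CC(C)=CC(=O)Cl
Why: Acylation of the C3 hydroxyl through the acylpyridinium ion; pyridine instead of a trialkylamine avoids vinylketene formation and deconjugation of the senecioate.

## Compound list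

1 | 3-methylfuran-2-carbaldehyde | Cc1ccoc1C=O | starting material
2 | isopropylmagnesium chloride | CC(C)[Mg]Cl | starting material
3 | 2-methyl-1-(3-methylfuran-2-yl)propan-1-ol, racemic | Cc1ccoc1C(O)C(C)C | intermediate
4 | (4S,5R)-4-hydroxy-2-methyl-5-(propan-2-yl)cyclopent-2-en-1-one; trans; route labels C1 = C=O, C2 = CH(i-Pr), C3 = CH(OH), C4=C5(CH3) | O=C1[C@H](C(C)C)[C@@H](O)C=C1C | intermediate
5 | (4S,5R)-4-[(tert-butyldimethylsilyl)oxy]-2-methyl-5-(propan-2-yl)cyclopent-2-en-1-one | O=C1[C@H](C(C)C)[C@@H](O[Si](C)(C)C(C)(C)C)C=C1C | intermediate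
6 | 2-(2-bromoethyl)-1,3-dioxolane | BrCCC1OCCO1 | starting material
7 | propyne | CC#C | starting material
8 | [2-(1,3-dioxolan-2-yl)ethyl]magnesium bromide (not isolated) | Br[Mg]CCC1OCCO1 | intermediate
9 | [2-(1,3-dioxolan-2-yl)ethyl]copper, as its MgBr2 complex (not isolated) | [Cu]CCC1OCCO1 | intermediate
10 | [(1Z)-4-(1,3-dioxolan-2-yl)-2-methylbut-1-en-1-yl]copper (not isolated) | [Cu]/C=C(C)\CCC1OCCO1 | intermediate
11 | 2-[(3Z)-4-iodo-3-methylbut-3-en-1-yl]-1,3-dioxolane | I/C=C(C)\CCC1OCCO1 | intermediate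
12 | (4Z)-5-iodo-4-methylpent-4-enal | I/C=C(C)\CCC=O | intermediate
13 | lithium (4S,5R)-4-[(tert-butyldimethylsilyl)oxy]-2-methyl-5-(propan-2-yl)cyclopent-1-en-1-olate (not isolated) | [Li]OC1=C(C)C[C@H](O[Si](C)(C)C(C)(C)C)[C@H]1C(C)C | intermediate
14 | (2S,4S,5R)-4-[(tert-butyldimethylsilyl)oxy]-2-[(4Z)-1-hydroxy-5-iodo-4-methylpent-4-en-1-yl]-2-methyl-5-(propan-2-yl)cyclopentan-1-one; side chain on C5 trans to the C2 isopropyl; both epimers at C6 | O=C1[C@H](C(C)C)[C@@H](O[Si](C)(C)C(C)(C)C)C[C@@]1(C)C(O)CC/C(C)=C\I | intermediate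
15 | (1R,7S,9S,10R)-9-[(tert-butyldimethylsilyl)oxy]-3,7-dimethyl-10-(propan-2-yl)bicyclo[5.3.0]dec-2-ene-1,6-diol; cis-fused; C1–OH, C5–CH3 and C2–isopropyl on one face, C3–OTBS on the other; both epimers at C6 | O[C@]12[C@H](C(C)C)[C@@H](O[Si](C)(C)C(C)(C)C)C[C@@]1(C)C(O)CCC(C)=C2 | intermediate
16 | (1R,7R,9S,10R)-9-[(tert-butyldimethylsilyl)oxy]-1-hydroxy-3,7-dimethyl-10-(propan-2-yl)bicyclo[5.3.0]dec-2-en-6-one (locants as in 15) | O[C@]12[C@H](C(C)C)[C@@H](O[Si](C)(C)C(C)(C)C)C[C@@]1(C)C(=O)CCC(C)=C2 | intermediate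
17 | (1R,2R,3S,7R,9S,10R)-9-[(tert-butyldimethylsilyl)oxy]-2,3-epoxy-1-hydroxy-3,7-dimethyl-10-(propan-2-yl)bicyclo[5.3.0]decan-6-one; epoxide oxygen cis to C1–OH | O[C@]12[C@H](C(C)C)[C@@H](O[Si](C)(C)C(C)(C)C)C[C@@]1(C)C(=O)CC[C@]3(C)O[C@H]23 | intermediate
18 | O1-diethylboryl chelate of 17 (not isolated) | CCB(CC)O[C@]12[C@H](C(C)C)[C@@H](O[Si](C)(C)C(C)(C)C)C[C@@]1(C)C(=O)CC[C@]3(C)O[C@H]23 | intermediate
19 | (1R,2R,3S,6R,7S,9S,10R)-9-[(tert-butyldimethylsilyl)oxy]-2,3-epoxy-3,7-dimethyl-10-(propan-2-yl)bicyclo[5.3.0]decane-1,6-diol; C6–OH cis to C1–OH and C5–CH3 | O[C@]12[C@H](C(C)C)[C@@H](O[Si](C)(C)C(C)(C)C)C[C@@]1(C)[C@H](O)CC[C@]3(C)O[C@H]23 | intermediate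
20 | C6 methanesulfonate of 19 (not isolated) | O[C@]12[C@H](C(C)C)[C@@H](O[Si](C)(C)C(C)(C)C)C[C@@]1(C)[C@H](OS(C)(=O)=O)CC[C@]3(C)O[C@H]23 | intermediate
21 | (1S,3R,4S,6E,10S)-4-[(tert-butyldimethylsilyl)oxy]-6,10-dimethyl-3-(propan-2-yl)-11-oxabicyclo[8.1.0]undec-6-en-2-one; ten-membered ring with C1 ketone, (E)-C5=C6 and cis-C9,C10-epoxide | O=C1[C@H](C(C)C)[C@@H](O[Si](C)(C)C(C)(C)C)C/C(C)=C/CC[C@]2(C)O[C@H]12 | intermediate
22 | (1R,2R,3S,4S,6E,10S)-4-[(tert-butyldimethylsilyl)oxy]-6,10-dimethyl-3-(propan-2-yl)-11-oxabicyclo[8.1.0]undec-6-en-2-ol | O[C@@H]1[C@H](C(C)C)[C@@H](O[Si](C)(C)C(C)(C)C)C/C(C)=C/CC[C@]2(C)O[C@H]12 | intermediate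
23 | (1R,2R,3S,4S,6E,10S)-4-[(tert-butyldimethylsilyl)oxy]-6,10-dimethyl-3-(propan-2-yl)-11-oxabicyclo[8.1.0]undec-6-en-2-yl acetate | CC(=O)O[C@@H]1[C@H](C(C)C)[C@@H](O[Si](C)(C)C(C)(C)C)C/C(C)=C/CC[C@]2(C)O[C@H]12 | intermediate
24 | (1R,2R,3R,4S,6E,10S)-4-hydroxy-6,10-dimethyl-3-(propan-2-yl)-11-oxabicyclo[8.1.0]undec-6-en-2-yl acetate | CC(=O)O[C@@H]1[C@H](C(C)C)[C@@H](O)C/C(C)=C/CC[C@]2(C)O[C@H]12 | intermediate
25 | (1R,2R,3R,4S,6E,10S)-2-(acetyloxy)-6,10-dimethyl-3-(propan-2-yl)-11-oxabicyclo[8.1.0]undec-6-en-4-yl 3-methylbut-2-enoate | CC(=O)O[C@@H]1[C@H](C(C)C)[C@@H](OC(=O)C=C(C)C)C/C(C)=C/CC[C@]2(C)O[C@H]12 | target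

## Step count and risk

Total: 15 steps. Longest linear sequence: 13 steps (steps 1–3 and 6–15); steps 4–5 make the side fragment.

The three steps most likely to fail:

**Step 2 (the proposed new enantioselective oxa-Piancatelli rearrangement).** The risks are low enantioselectivity, because water competes with ion pairing, and slow turnover. The fallback uses known chemistry, sets out from 3 and returns at 4. Compound 3 is rearranged with Dy(OTf)3 (10 mol %) in MeCN–H2O at 80 °C, the established lanthanide-triflate Piancatelli rearrangement. This gives racemic trans material, that is 4 together with its antipode (4R,5S)-4-hydroxy-2-methyl-5-(propan-2-yl)cyclopent-2-en-1-one F1. Burkholderia cepacia lipase (Amano PS) with vinyl acetate in MTBE then acetylates the antipode to (4R,5S)-4-(acetyloxy)-2-methyl-5-(propan-2-yl)cyclopent-2-en-1-one F2. Unreacted 4 is separated by chromatography and enters step 3.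

**Step 7 (anionic cyclisation onto a ketone flanked by a quaternary and a branched carbon).** The risks are attack or enolisation by t-BuLi and retro-aldol of the lithium aldolate. The fallback changes the ring-closing bond from C1–C10 addition to C9=C10 metathesis; it sets out from 5 and returns at 15. Reductive aldol of 5 (LiBH(s-Bu)3, then purchased 4-methylpent-4-enal, C=C(C)CCC=O) gives (2S,4S,5R)-4-[(tert-butyldimethylsilyl)oxy]-2-(1-hydroxy-4-methylpent-4-en-1-yl)-2-methyl-5-(propan-2-yl)cyclopentan-1-one F3. CeCl3-promoted addition of CH2=CHMgBr to the ring ketone, anti to the isopropyl group, gives the 1-vinyl diol F4. Ring-closing metathesis with the second-generation Grubbs catalyst (H2IMes)(PCy3)Cl2Ru=CHPh in toluene at 80 °C closes the trisubstituted cycloheptene with loss of ethene and gives 15.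

**Step 11 (Grob fragmentation next to an epoxide).** The risks are E2 loss of the mesylate, base damage to the epoxy ketone, and loss of material if the aldol of step 6 gave the other C5 epimer. The fallback moves the epoxidation behind the ring expansion; it sets out from 16 and returns at 21. Compound 16 is reduced with Et2BOMe/NaBH4 to the syn-diol (1R,6R,7S,9S,10R)-9-[(tert-butyldimethylsilyl)oxy]-3,7-dimethyl-10-(propan-2-yl)bicyclo[5.3.0]dec-2-ene-1,6-diol F5. Mesylation (MsCl, Et3N) gives its C6 mesylate F6, which fragments with t-BuOK to the (2Z,6E)-cyclodeca-2,6-dienone F7. Weitz–Scheffer epoxidation of the enone (t-BuOOH, DBU, THF, 0 °C) then gives 21. In this order both C5 epimers from step 6 converge on F7, and the epoxide face is set by peripheral attack on the ten-membered ring, which would have to be checked by experiment.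

Further compounds

F1 | step 2 | (4R,5S)-4-hydroxy-2-methyl-5-(propan-2-yl)cyclopent-2-en-1-one | O=C1[C@@H](C(C)C)[C@H](O)C=C1C
F2 | step 2 | (4R,5S)-4-(acetyloxy)-2-methyl-5-(propan-2-yl)cyclopent-2-en-1-one | O=C1[C@@H](C(C)C)[C@H](OC(C)=O)C=C1C
F3 | step 7 | (2S,4S,5R)-4-[(tert-butyldimethylsilyl)oxy]-2-(1-hydroxy-4-methylpent-4-en-1-yl)-2-methyl-5-(propan-2-yl)cyclopentan-1-one, both carbinol epimers | O=C1[C@H](C(C)C)[C@@H](O[Si](C)(C)C(C)(C)C)C[C@@]1(C)C(O)CCC(C)=C
F4 | step 7 | 1-vinyl diol: 4-[(tert-butyldimethylsilyl)oxy]-1-ethenyl-2-(1-hydroxy-4-methylpent-4-en-1-yl)-2-methyl-5-(propan-2-yl)cyclopentan-1-ol, vinyl trans to isopropyl and cis to the side chain | O[C@]1(C=C)[C@H](C(C)C)[C@@H](O[Si](C)(C)C(C)(C)C)C[C@@]1(C)C(O)CCC(C)=C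
F5 | step 11 | (1R,6R,7S,9S,10R)-9-[(tert-butyldimethylsilyl)oxy]-3,7-dimethyl-10-(propan-2-yl)bicyclo[5.3.0]dec-2-ene-1,6-diol | O[C@]12[C@H](C(C)C)[C@@H](O[Si](C)(C)C(C)(C)C)C[C@@]1(C)[C@H](O)CCC(C)=C2
F6 | step 11 | C6 methanesulfonate of F5 | O[C@]12[C@H](C(C)C)[C@@H](O[Si](C)(C)C(C)(C)C)C[C@@]1(C)[C@H](OS(C)(=O)=O)CCC(C)=C2
F7 | step 11 | (2Z,6E,9S,10R)-9-[(tert-butyldimethylsilyl)oxy]-3,7-dimethyl-10-(propan-2-yl)cyclodeca-2,6-dien-1-one | O=C1[C@H](C(C)C)[C@@H](O[Si](C)(C)C(C)(C)C)C/C(C)=C/CC/C(C)=C\1
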